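**Retrosynthetic overview**
1. The C5–O ester bond is made last from the anti-1,3-diol and 3,4-dimethoxybenzoyl chloride; the C5 stereocentre comes from hydroxyl-directed reduction of a β-hydroxy enone.
2. Ring B (C3a–C4–C5–C6–C7–C8–C8a) is closed last, at C3a–C4, by a SmI2 reductive aldol (Reformatsky-type) cyclisation of a bromomethyl (Z)-enone onto the ring A ketone; both carbons are electrophilic in the precursor and are joined by polarity reversal.
3. Enabling feature: the C3a(OH)–C4H2–C5(O) 1,3-dioxygen (aldol) array of ring B beside the C6=C7 double bond, a latent β-hydroxy enone, with C3a at the ring fusion next to the quaternary C8a that carries the tether; the precursor is a monocyclic cyclopentanone with an achiral side chain.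
4. Side chain: C8a–CH2–CHO → (Z)-vinyl iodide (Stork–Zhao) → 1-ethoxyvinyl (Stille) → bromomethyl ketone; C8a is set by a Claisen rearrangement anti to the isopropyl group, and the C3a ketone by ozonolysis of the resulting exocyclic methylene.
5. Ring A is formed first, from (S)-limonene: hydrogenation, ozonolysis and aldol condensation to the cyclopentene carbaldehyde (C3 stereocentre from the chiral pool); ring B follows in the key step.

Key step: step 11

Remark: locants C1 to C8a are those of the hydroazulene skeleton of the target (ring A: C1, C2, C3, C3a, C8a; ring B: C3a, C4, C5, C6, C7, C8, C8a) and are used for the same atoms in all precursors; (S)-(−)-limonene of high enantiomeric purity is assumed as the source of the C3 stereocentre.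

Step 1
Reactants: 1 (S)-(−)-limonene, (4S)-1-methyl-4-(prop-1-en-2-yl)cyclohex-1-ene
Product: 2 (4S)-1-methyl-4-(propan-2-yl)cyclohex-1-ene
Conditions: H2 (1 atm, stopped after 1 equiv), PtO2 (cat.), EtOH, rt
Reagents that add atoms: none
Why: Heterogeneous hydrogenation over PtO2 saturates the unhindered 1,1-disubstituted isopropenyl alkene well before the trisubstituted ring alkene (chemoselective alkene hydrogenation), and the stereocentre, the later C3, is not involved.

Step 2
Reactants: 2 (4S)-1-methyl-4-(propan-2-yl)cyclohex-1-ene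
Product: 4 (3S)-6-oxo-3-(propan-2-yl)heptanal, via secondary ozonide 3 (not isolated)
Conditions: O3, CH2Cl2, −78 °C; then Me2S, −78 °C to rt
Reagents that add atoms: ozone ([O-][O+]=O)
Why: Ozonolysis with reductive work-up cleaves the only remaining double bond to the methyl ketone and the aldehyde under neutral conditions that leave the stereocentre untouched.

Step 3
Reactants: 4 (3S)-6-oxo-3-(propan-2-yl)heptanal
Product: 5 (5R)-2-methyl-5-(propan-2-yl)cyclopent-1-ene-1-carbaldehyde
Conditions: piperidine (cat.), AcOH (cat.), toluene, 80 °C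
Reagents that add atoms: none
Why: Intramolecular aldol condensation under piperidinium acetate catalysis (the enamine of the aldehyde adds to the methyl ketone in a 5-exo-trig closure, then water is lost) forms ring A as the conjugated cyclopentene carbaldehyde, and the isopropyl-bearing carbon, which is not deprotonated in this mode, keeps its configuration.

Step 4
Reactants: 5 (5R)-2-methyl-5-(propan-2-yl)cyclopent-1-ene-1-carbaldehyde
Product: 6 [(5R)-2-methyl-5-(propan-2-yl)cyclopent-1-en-1-yl]methanol
Conditions: NaBH4, CeCl3·7H2O, MeOH, 0 °C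
Reagents that add atoms: none
Why: Luche reduction gives selective 1,2-reduction of the enal to the primary allylic alcohol without touching the tetrasubstituted alkene.

Step 5
Reactants: 6 [(5R)-2-methyl-5-(propan-2-yl)cyclopent-1-en-1-yl]methanol; 7 ethyl vinyl ether
Product: 8 (5R)-1-[(ethenyloxy)methyl]-2-methyl-5-(propan-2-yl)cyclopent-1-ene
Conditions: Pd(OAc)2 (5 mol%), 1,10-phenanthroline (6 mol%), 7 (excess, as solvent), rt
Reagents that add atoms: ethyl vinyl ether 7 (C=COCC)
Why: Pd(OAc)2/phenanthroline-catalysed transfer vinylation (vinyl ether exchange) turns the primary allylic alcohol into the allyl vinyl ether without isomerising the alkene.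

Step 6
Reactants: 8 (5R)-1-[(ethenyloxy)methyl]-2-methyl-5-(propan-2-yl)cyclopent-1-ene
Product: 9 2-[(1R,3R)-1-methyl-2-methylidene-3-(propan-2-yl)cyclopentyl]acetaldehyde
Conditions: toluene, 180 °C, sealed tube
Reagents that add atoms: none
Why: Thermal Claisen rearrangement through a chair-like [3,3] transition state creates the quaternary C8a centre and moves the double bond into the exocyclic position, and because the O–CH2 arm on the alkene carbon swings to the ring face opposite to the neighbouring isopropyl group the new C8a–C8 bond should form anti to it (methyl and isopropyl cis).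

Step 7
Reactants: 9 2-[(1R,3R)-1-methyl-2-methylidene-3-(propan-2-yl)cyclopentyl]acetaldehyde
Product: 11 2-[(1R,3R)-1-methyl-2-oxo-3-(propan-2-yl)cyclopentyl]acetaldehyde, via secondary ozonide 10 (not isolated)
Conditions: O3, CH2Cl2, −78 °C; then Me2S, −78 °C to rt
Reagents that add atoms: ozone ([O-][O+]=O)
Why: Ozonolysis of the electron-rich 1,1-disubstituted exocyclic alkene releases the ring A ketone (the later C3a) under neutral conditions, so that the now epimerisable C3 centre beside it is not scrambled.

Step 8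
Reactants: 11 2-[(1R,3R)-1-methyl-2-oxo-3-(propan-2-yl)cyclopentyl]acetaldehyde; 12 ethyl(triphenyl)phosphonium iodide
Product: 13 (2R,5R)-2-[(2Z)-3-iodobut-2-en-1-yl]-2-methyl-5-(propan-2-yl)cyclopentan-1-one
Conditions: 12, n-BuLi, THF, 0 °C; I2, −78 °C; NaN(SiMe3)2, −20 °C; then 11, −78 °C to −20 °C
Reagents that add atoms: ethyl(triphenyl)phosphonium iodide 12 (CC[P+](c1ccccc1)(c1ccccc1)c1ccccc1.[I-]); iodine (II)
Why: Stork–Zhao olefination (Wittig reaction of the α-iodo ylide made in the flask) reacts only at the aldehyde, the hindered ketone being inert, and should give the trisubstituted (Z)-vinyl iodide by kinetic control, which fixes the cis relation of C8 and the later C5 across C6=C7 that ring B needs.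

Step 9
Reactants: 13 (2R,5R)-2-[(2Z)-3-iodobut-2-en-1-yl]-2-methyl-5-(propan-2-yl)cyclopentan-1-one; 14 tributyl(1-ethoxyethenyl)stannane
Product: 15 (2R,5R)-2-[(2Z)-4-ethoxy-3-methylpenta-2,4-dien-1-yl]-2-methyl-5-(propan-2-yl)cyclopentan-1-one
Conditions: 14, PdCl2(PPh3)2 (5 mol%), CuI (10 mol%), DMF, 60 °C
Reagents that add atoms: tributyl(1-ethoxyethenyl)stannane 14 (CCCC[Sn](CCCC)(CCCC)C(=C)OCC)
Why: Stille coupling proceeds with retention of alkene geometry and adds C5 and C4 as a 1-ethoxyvinyl group, a masked acetyl group, under neutral conditions that tolerate the ketone.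

Step 10
Reactants: 15 (2R,5R)-2-[(2Z)-4-ethoxy-3-methylpenta-2,4-dien-1-yl]-2-methyl-5-(propan-2-yl)cyclopentan-1-one
Product: 16 (2R,5R)-2-[(2Z)-5-bromo-3-methyl-4-oxopent-2-en-1-yl]-2-methyl-5-(propan-2-yl)cyclopentan-1-one
Conditions: N-bromosuccinimide, NaHCO3, THF/H2O (4:1), 0 °C
Reagents that add atoms: N-bromosuccinimide (O=C1CCC(=O)N1Br); water (O)
Why: Electrophilic bromination of the enol ether at its terminal carbon (C4) and hydrolysis of the resulting oxocarbenium ion give the bromomethyl ketone, since the enol ether is far more nucleophilic than the trisubstituted alkene and the buffered medium avoids Z to E isomerisation of the enone.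

Step 11
Reactants: 16 (2R,5R)-2-[(2Z)-5-bromo-3-methyl-4-oxopent-2-en-1-yl]-2-methyl-5-(propan-2-yl)cyclopentan-1-one
Product: 18 (3R,3aS,8aR)-3a-hydroxy-6,8a-dimethyl-3-(propan-2-yl)-2,3,3a,4,8,8a-hexahydroazulen-5(1H)-one, via trivalent samarium dienolate 17 (not isolated)
Conditions: SmI2 (2.5 equiv), THF, high dilution, −78 °C to −40 °C; then sat. aq. NH4Cl
Reagents that add atoms: none
Why: Two SmI2 each transfer one electron to the C4–Br bond of 16 to give the trivalent samarium dienolate 17 (C4=C5(O–Sm)–C6=C7), whose nucleophilic C4 adds to the C3a ketone through a samarium-chelated closed transition state, so that two carbons that are both electrophilic in 16 are joined by polarity reversal; the closest known reaction type is the SmI2-mediated intramolecular Reformatsky-type aldol cyclisation of α-bromo ketones onto carbonyl groups, which is established for medium rings. Ring B is closed in a 7-(enolendo)-exo-trig mode. The new C3a stereocentre is controlled by the C8a tether, which can deliver C4 only to the ring A face that carries the C8 methylene, and by the C3 isopropyl and C8a methyl groups, which shield the other face, so that the cis-fused hydroxy ketone with the hydroxyl syn to both groups should result. The step needs chemoselective reduction of the α-bromo ketone in the presence of the enone and the ring ketone (C–Br cleavage is far faster at −78 °C without additives), bond formation at C4 rather than at C6 (a fully substituted, non-nucleophilic position of the cross-conjugated dienolate) and retention of the (Z)-C6=C7 geometry, all of which the non-basic, low-temperature conditions secure, as they also protect the epimerisable C3 centre. The Z geometry fixed in steps 8 and 9 is what brings C4 within reach of C3a.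

Step 12
Reactants: 18 (3R,3aS,8aR)-3a-hydroxy-6,8a-dimethyl-3-(propan-2-yl)-2,3,3a,4,8,8a-hexahydroazulen-5(1H)-one
Product: 19 (3R,3aS,5R,8aR)-6,8a-dimethyl-3-(propan-2-yl)-2,3,4,5,8,8a-hexahydroazulene-3a,5(1H)-diol
Conditions: Me4NBH(OAc)3, MeCN/AcOH (1:1), −30 °C
Reagents that add atoms: none
Why: Evans–Saksena reduction, in which the C3a hydroxyl exchanges onto boron and delivers hydride intramolecularly to the C5 carbonyl on its own face of ring B, should set C5 with its oxygen anti to the C3a hydroxyl (5R) and give 1,2-reduction only.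

Step 13
Reactants: 19 (3R,3aS,5R,8aR)-6,8a-dimethyl-3-(propan-2-yl)-2,3,4,5,8,8a-hexahydroazulene-3a,5(1H)-diol; 20 3,4-dimethoxybenzoyl chloride
Product: 21 (3R,3aS,5R,8aR)-3a-hydroxy-6,8a-dimethyl-3-(propan-2-yl)-1,2,3,3a,4,5,8,8a-octahydroazulen-5-yl 3,4-dimethoxybenzoate
Conditions: 20, Et3N, DMAP (cat.), CH2Cl2, 0 °C to rt
Reagents that add atoms: 3,4-dimethoxybenzoyl chloride 20 (COc1ccc(C(=O)Cl)cc1OC)
Why: DMAP-catalysed acylation (nucleophilic catalysis via the acylpyridinium ion) esterifies the secondary allylic C5 hydroxyl with retention, the tertiary ring-fusion hydroxyl being too hindered to compete.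

**Compound list**
1 | (S)-(−)-limonene, (4S)-1-methyl-4-(prop-1-en-2-yl)cyclohex-1-ene | CC1=CC[C@H](CC1)C(C)=C | starting material
2 | (4S)-1-methyl-4-(propan-2-yl)cyclohex-1-ene | CC1=CC[C@H](CC1)C(C)C | intermediate
3 | secondary ozonide of 2, 1-methyl-4-(propan-2-yl)-7,8,9-trioxabicyclo[4.2.1]nonane (not isolated; isopropyl centre as in 2, bridgeheads not defined) | CC12CC[C@H](C(C)C)CC(OO1)O2 | intermediate
4 | (3S)-6-oxo-3-(propan-2-yl)heptanal | O=CC[C@H](CCC(C)=O)C(C)C | intermediate
5 | (5R)-2-methyl-5-(propan-2-yl)cyclopent-1-ene-1-carbaldehyde | O=CC1=C(C)CC[C@@H]1C(C)C | intermediate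
6 | [(5R)-2-methyl-5-(propan-2-yl)cyclopent-1-en-1-yl]methanol | OCC1=C(C)CC[C@@H]1C(C)C | intermediate
7 | ethyl vinyl ether (ethoxyethene) | C=COCC | starting material
8 | (5R)-1-[(ethenyloxy)methyl]-2-methyl-5-(propan-2-yl)cyclopent-1-ene | C=COCC1=C(C)CC[C@@H]1C(C)C | intermediate
9 | 2-[(1R,3R)-1-methyl-2-methylidene-3-(propan-2-yl)cyclopentyl]acetaldehyde | O=CC[C@@]1(C)CC[C@H](C(C)C)C1=C | intermediate
10 | secondary ozonide of 9, 2-[6-methyl-9-(propan-2-yl)-1,2,4-trioxaspiro[4.4]nonan-6-yl]acetaldehyde (not isolated; ring centres as in 9, spiro centre not defined) | O=CC[C@@]1(C)CC[C@H](C(C)C)C12OCOO2 | intermediate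
11 | 2-[(1R,3R)-1-methyl-2-oxo-3-(propan-2-yl)cyclopentyl]acetaldehyde | O=CC[C@@]1(C)CC[C@H](C(C)C)C1=O | intermediate
12 | ethyl(triphenyl)phosphonium iodide | CC[P+](c1ccccc1)(c1ccccc1)c1ccccc1.[I-] | starting material
13 | (2R,5R)-2-[(2Z)-3-iodobut-2-en-1-yl]-2-methyl-5-(propan-2-yl)cyclopentan-1-one | C/C(I)=C/C[C@@]1(C)CC[C@H](C(C)C)C1=O | intermediate
14 | tributyl(1-ethoxyethenyl)stannane | CCCC[Sn](CCCC)(CCCC)C(=C)OCC | starting material
15 | (2R,5R)-2-[(2Z)-4-ethoxy-3-methylpenta-2,4-dien-1-yl]-2-methyl-5-(propan-2-yl)cyclopentan-1-one | CCOC(=C)/C(C)=C\C[C@@]1(C)CC[C@H](C(C)C)C1=O | intermediate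
16 | (2R,5R)-2-[(2Z)-5-bromo-3-methyl-4-oxopent-2-en-1-yl]-2-methyl-5-(propan-2-yl)cyclopentan-1-one | BrCC(=O)/C(C)=C\C[C@@]1(C)CC[C@H](C(C)C)C1=O | intermediate
17 | trivalent samarium dienolate of 16, diiodosamarium enolate (not isolated) | C=C(O[Sm](I)I)/C(C)=C\C[C@@]1(C)CC[C@H](C(C)C)C1=O | intermediate
18 | (3R,3aS,8aR)-3a-hydroxy-6,8a-dimethyl-3-(propan-2-yl)-2,3,3a,4,8,8a-hexahydroazulen-5(1H)-one | O=C1C[C@]2(O)[C@@H](C(C)C)CC[C@]2(C)CC=C1C | intermediate
19 | (3R,3aS,5R,8aR)-6,8a-dimethyl-3-(propan-2-yl)-2,3,4,5,8,8a-hexahydroazulene-3a,5(1H)-diol | O[C@@H]1C[C@]2(O)[C@@H](C(C)C)CC[C@]2(C)CC=C1C | intermediate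
20 | 3,4-dimethoxybenzoyl chloride | COc1ccc(C(=O)Cl)cc1OC | starting material
21 | (3R,3aS,5R,8aR)-3a-hydroxy-6,8a-dimethyl-3-(propan-2-yl)-1,2,3,3a,4,5,8,8a-octahydroazulen-5-yl 3,4-dimethoxybenzoate | COc1ccc(C(=O)O[C@@H]2C[C@]3(O)[C@@H](C(C)C)CC[C@]3(C)CC=C2C)cc1OC | target

Total step count: 13. Longest linear sequence: 13 steps (1 to 21).

**Steps most likely to fail, with fallbacks**

Step 11. The samarium dienolate may be protonated, or the aldolate may revert by retro-aldol cleavage, faster than the seven-membered ring closes onto the hindered ketone. The fallback closes ring B at C5–C6 instead of C3a–C4, by a Nozaki–Hiyama–Kishi reaction. It sets out from 13. Addition of allylmagnesium bromide in the presence of CeCl3 (THF, −78 °C), from the face anti to the isopropyl group, should give (1S,2R,5R)-2-[(2Z)-3-iodobut-2-en-1-yl]-2-methyl-5-(propan-2-yl)-1-(prop-2-en-1-yl)cyclopentan-1-ol F1. Lemieux–Johnson cleavage of its terminal alkene (OsO4 cat., NaIO4, 2,6-lutidine, dioxane/H2O), to which the electron-poor vinyl iodide should be inert, should give 2-[(1S,2R,5R)-1-hydroxy-2-[(2Z)-3-iodobut-2-en-1-yl]-2-methyl-5-(propan-2-yl)cyclopentyl]acetaldehyde F2. Intramolecular Nozaki–Hiyama–Kishi coupling (CrCl2, NiCl2 cat., DMSO, high dilution) should then give (3R,3aS,8aR)-6,8a-dimethyl-3-(propan-2-yl)-2,3,4,5,8,8a-hexahydroazulene-3a,5(1H)-diol F3 as a mixture of C5 epimers. Oxidation of the allylic C5 alcohol with MnO2 comes back to the route at 18.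

Step 8. Z/E control may erode in the iodo-olefination, and the basic ylide may enolise the keto aldehyde. The fallback builds the alkene geometry by stepwise cross-coupling instead of by Wittig selectivity. It sets out from 11. Ramirez olefination (CBr4, PPh3, CH2Cl2, 0 °C), which should touch only the aldehyde, should give (2R,5R)-2-(3,3-dibromoprop-2-en-1-yl)-2-methyl-5-(propan-2-yl)cyclopentan-1-one F4. Trans-selective Negishi monomethylation (Me2Zn, PdCl2(DPEphos) cat., THF), which replaces the less hindered bromine trans to the chain with retention, should give (2R,5R)-2-[(2Z)-3-bromobut-2-en-1-yl]-2-methyl-5-(propan-2-yl)cyclopentan-1-one F5. Stille coupling of F5 with 14 (Pd2(dba)3, P(t-Bu)3, CsF, dioxane) comes back to the route at 15.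

Step 12. The hindered tertiary hydroxyl may exchange onto boron too slowly, so that external hydride attack competes and facial selectivity at C5 is lost. The fallback gives up internal delivery and uses chelation-controlled external reduction followed by esterification with inversion. It sets out from 18. Narasaka–Prasad reduction (Et2BOMe, NaBH4, THF/MeOH, −78 °C) should give the 1,3-syn diol (3R,3aS,5S,8aR)-6,8a-dimethyl-3-(propan-2-yl)-2,3,4,5,8,8a-hexahydroazulene-3a,5(1H)-diol F6. Mitsunobu esterification of F6 with 3,4-dimethoxybenzoic acid (PPh3, DIAD, THF, 0 °C) inverts C5 and comes back to the route at 21; any 5R diol 19 formed alongside continues through step 13.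

**Further compounds**
F1 | step 11 | (1S,2R,5R)-2-[(2Z)-3-iodobut-2-en-1-yl]-2-methyl-5-(propan-2-yl)-1-(prop-2-en-1-yl)cyclopentan-1-ol | C=CC[C@]1(O)[C@@H](C(C)C)CC[C@]1(C)C/C=C(/C)I
F2 | step 11 | 2-[(1S,2R,5R)-1-hydroxy-2-[(2Z)-3-iodobut-2-en-1-yl]-2-methyl-5-(propan-2-yl)cyclopentyl]acetaldehyde | O=CC[C@]1(O)[C@@H](C(C)C)CC[C@]1(C)C/C=C(/C)I
F3 | step 11 | (3R,3aS,8aR)-6,8a-dimethyl-3-(propan-2-yl)-2,3,4,5,8,8a-hexahydroazulene-3a,5(1H)-diol, C5 epimers | OC1C[C@]2(O)[C@@H](C(C)C)CC[C@]2(C)CC=C1C
F4 | step 8 | (2R,5R)-2-(3,3-dibromoprop-2-en-1-yl)-2-methyl-5-(propan-2-yl)cyclopentan-1-one | BrC(Br)=CC[C@@]1(C)CC[C@H](C(C)C)C1=O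
F5 | step 8 | (2R,5R)-2-[(2Z)-3-bromobut-2-en-1-yl]-2-methyl-5-(propan-2-yl)cyclopentan-1-one | C/C(Br)=C/C[C@@]1(C)CC[C@H](C(C)C)C1=O
F6 | step 12 | (3R,3aS,5S,8aR)-6,8a-dimethyl-3-(propan-2-yl)-2,3,4,5,8,8a-hexahydroazulene-3a,5(1H)-diol | O[C@H]1C[C@]2(O)[C@@H](C(C)C)CC[C@]2(C)CC=C1C
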